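A direct plan would make the ten-membered ring by cleaving a bicycle: 2-methyl-5-(propan-2-yl)cyclopentan-1-one A1 would be taken by aldol addition, vinyl addition and ring-closing metathesis to the hydroazulene-3a,8-diol A2, whose monosulfonate would be fragmented (Grob) to the racemic (2Z,6Z)-dienone A3.
A3 would then be reduced to the cis-dienol A4 by asymmetric hydrogenation with dynamic kinetic resolution, and A4 would be esterified.
Weakest steps: (a) the fragmentation, because the sulfonate C–O bond must lie anti-periplanar to the ring-fusion bond while A2 would arise as a mixture of ring-fusion epimers, so only part of the material could react, and three stereocentres would be built only to be erased.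
(b) The reduction of A3, because both stereocentres of the target would depend on one unprecedented dynamic kinetic resolution of a base-labile ten-membered enone, at the end of a racemic sequence.
(c) The aldol addition of a tetrasubstituted enolate, because its syn/anti ratio alone would decide the geometry of the 6,7-alkene and could not be corrected later.

**Retrosynthetic overview**
The target is a (2Z,6Z)-farnesane in which C1 (the carbinol carbon of the ten-membered ring) is bonded to C10 (the ring carbon that carries the isopropyl group); these two atoms are the only stereocentres, and ring numbering equals farnesane numbering.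
Disconnections: (a) the ester C1–O bond, made with inversion by a Mitsunobu reaction of vanillic acid on the trans-dienol 13; (b) the ring bond C1–C10, made by an enantioselective chromium-mediated intramolecular allylation of the open-chain bromo-aldehyde 10, the same bond that closes the germacrane ring in biosynthesis; (c) 10 from nerol (C5–C12) and methyl acetoacetate (C1–C4).
The ten-membered ring is the only ring; it closes in step 9 together with both stereocentres, and the isopropyl group appears last by hydrogenation of the isopropenyl group that the allylation leaves.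
Both (Z)-alkenes are fixed in the open chain before the ring exists (no fragmentation geometry), the carbinol is never a ketone (no late reduction), and the trans outcome of the allylation is consumed, not corrected, by the invertive esterification.

Key step: step 9

Assumption: the sense of induction of the chiral chromium catalyst is assigned by analogy with open-chain enals; the ligand antipode that gives (1R,10S)-13 would be fixed in a test run by Mosher ester analysis.

Step 1
Reactants: 1 nerol [(2Z)-3,7-dimethylocta-2,6-dien-1-ol]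
Product: 2 neryl bromide [(2Z)-1-bromo-3,7-dimethylocta-2,6-diene]
Conditions: PBr3 (0.4 equiv), Et2O, −10 °C; used crude
Reagents that add atoms: phosphorus tribromide BrP(Br)Br
Why: SN2-type bromination of a primary allylic alcohol through its phosphite ester at low temperature, which keeps the (2Z) geometry and avoids allylic transposition.

Step 2
Reactants: 2 neryl bromide; 3 methyl acetoacetate (methyl 3-oxobutanoate)
Product: 4 methyl (6Z)-7,11-dimethyl-3-oxododeca-6,10-dienoate
Conditions: 3, NaH (1.1 equiv), THF, 0 °C; n-BuLi (1.05 equiv), 0 °C; then 2, 0 → 20 °C; 1 M HCl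
Reagents that add atoms: none
Why: Alkylation of the acetoacetate dianion at its more nucleophilic terminal (γ) carbon by the primary allylic bromide, which joins C4 to C5 and leaves the (Z)-alkene of the neryl unit untouched.

Step 3
Reactants: 4 methyl (6Z)-7,11-dimethyl-3-oxododeca-6,10-dienoate
Product: 5 methyl (2E,6Z)-7,11-dimethyl-3-[(trifluoromethanesulfonyl)oxy]dodeca-2,6,10-trienoate
Conditions: (CF3SO2)2O (1.3 equiv), aq Me4NOH (25 %, 3 equiv), hexanes, 5 → 20 °C
Reagents that add atoms: trifluoromethanesulfonic anhydride O=S(=O)(OS(=O)(=O)C(F)(F)F)C(F)(F)F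
Why: O-Sulfonylation of the non-chelated tetramethylammonium enolate, which adopts the dipole-minimised geometry and so gives the (E)-enol triflate with the chain cis to the ester, the arrangement that fixes the later (2Z)-alkene.

Step 4
Reactants: 5 methyl (2E,6Z)-7,11-dimethyl-3-[(trifluoromethanesulfonyl)oxy]dodeca-2,6,10-trienoate
Product: 6 methyl (2Z,6Z)-3,7,11-trimethyldodeca-2,6,10-trienoate
Conditions: MeMgBr (1.3 equiv), Fe(acac)3 (5 mol %), THF/NMP, −30 °C
Reagents that add atoms: methylmagnesium bromide C[Mg]Br
Why: Iron-catalysed cross-coupling of an alkenyl triflate with a Grignard reagent, which proceeds with retention of alkene geometry and is faster at −30 °C than attack on the ester, so the methyl group takes the place of the triflate and the enoate is (2Z).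

Step 5
Reactants: 6 methyl (2Z,6Z)-3,7,11-trimethyldodeca-2,6,10-trienoate
Product: 7 methyl (2Z,6Z,10E)-12-hydroxy-3,7,11-trimethyldodeca-2,6,10-trienoate
Conditions: SeO2 (0.2 equiv), t-BuOOH (3 equiv), salicylic acid (0.1 equiv), CH2Cl2, 0 → 20 °C, stopped at partial conversion
Reagents that add atoms: tert-butyl hydroperoxide CC(C)(C)OO (oxygen relayed by catalytic selenium dioxide O=[Se]=O)
Why: Riley allylic oxidation (ene reaction, then [2,3]-sigmatropic shift) made catalytic with t-BuOOH, which attacks the (E)-methyl group of the terminal, most accessible and most electron-rich trisubstituted alkene, the enoate alkene being deactivated.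

Step 6
Reactants: 7 methyl (2Z,6Z,10E)-12-hydroxy-3,7,11-trimethyldodeca-2,6,10-trienoate
Product: 8 methyl (2Z,6Z,10E)-12-bromo-3,7,11-trimethyldodeca-2,6,10-trienoate
Conditions: CBr4 (1.2 equiv), PPh3 (1.25 equiv), CH2Cl2, 0 °C
Reagents that add atoms: carbon tetrabromide BrC(Br)(Br)Br
Why: Appel bromination of the primary allylic alcohol under neutral conditions, an SN2 process without allylic transposition.

Step 7
Reactants: 8 methyl (2Z,6Z,10E)-12-bromo-3,7,11-trimethyldodeca-2,6,10-trienoate
Product: 9 (2Z,6Z,10E)-12-bromo-3,7,11-trimethyldodeca-2,6,10-trien-1-ol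
Conditions: i-Bu2AlH (2.2 equiv), CH2Cl2, −78 °C; aq potassium sodium tartrate
Reagents that add atoms: none
Why: 1,2-Reduction of the enoate by the aluminium hydride at −78 °C, a temperature at which the allylic bromide is not reduced and the (2Z) geometry is kept.

Step 8
Reactants: 9 (2Z,6Z,10E)-12-bromo-3,7,11-trimethyldodeca-2,6,10-trien-1-ol
Product: 10 (2Z,6Z,10E)-12-bromo-3,7,11-trimethyldodeca-2,6,10-trienal
Conditions: TEMPO (10 mol %), PhI(OAc)2 (1.1 equiv), CH2Cl2, 0 → 20 °C; used at once
Reagents that add atoms: none
Why: Oxoammonium (TEMPO) oxidation with PhI(OAc)2 as terminal oxidant, which converts (Z)-allylic alcohols into (Z)-enals without isomerisation and does not touch the allylic bromide.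

Step 9
Reactants: 10 (2Z,6Z,10E)-12-bromo-3,7,11-trimethyldodeca-2,6,10-trienal
Product: 13 (1R,2Z,6Z,10S)-3,7-dimethyl-10-(prop-1-en-2-yl)cyclodeca-2,6-dien-1-ol, via allylchromium aldehyde 11 (not isolated), via trimethylsilyl ether 12 (not isolated)
Conditions: CrCl2 (10 mol %), (S,S)-1,8-bis(4-isopropyl-4,5-dihydro-1,3-oxazol-2-yl)-3,6-diphenyl-9H-carbazole (12 mol %), i-Pr2NEt (30 mol %), Mn powder (3 equiv), Me3SiCl (2 equiv), THF, 25 °C, 10 added by syringe pump over 20 h (end concentration 0.005 M); then K2CO3 (0.2 equiv), MeOH, 0 °C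
Reagents that add atoms: none
Why: Proposed new method: a catalytic enantioselective intramolecular Nozaki–Hiyama–Kishi allylation that closes a ten-membered carbocycle, in which divalent chromium (regenerated from the trivalent state by Mn) inserts into the allylic C–Br bond of 10 to give allylchromium 11, which adds through its γ-carbon (C10) to the aldehyde carbon (C1) in a six-membered Zimmerman–Traxler chair inside the pocket of the tridentate ligand, and Me3SiCl frees the catalyst from the alkoxide as silyl ether 12. The closest known reaction types are the chromium/bis(oxazolinyl)carbazole-catalysed anti-selective crotylation and methallylation of aldehydes and the closure of ω-bromo-farnesals to ten-membered germacrane rings with stoichiometric CrCl2; only their combination in one ring closure is new. The ring closes in the 10-exo-trig mode at the C1–C10 bond, and the two (Z)-alkenes of 10 fold the chain so that the reacting ends are near. C1 and C10 are formed together: the allylchromium equilibrates to its (E)-form, the chair with both ring arms equatorial gives the anti adduct (hydroxyl and isopropenyl trans on the ring), and the ligand selects the aldehyde face, which should give (1R,10S). The step needs ring closure over oligomerisation, γ- over α-attack and an intact (2Z)-enal: slow addition keeps the stationary concentration of 11 minimal, allylchromium reagents react at the more substituted terminus, and the buffered, non-nucleophilic medium at 25 °C offers no path for enal isomerisation.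

Step 10
Reactants: 13 (1R,2Z,6Z,10S)-3,7-dimethyl-10-(prop-1-en-2-yl)cyclodeca-2,6-dien-1-ol; 14 vanillic acid (4-hydroxy-3-methoxybenzoic acid)
Product: 15 (1S,2Z,6Z,10S)-3,7-dimethyl-10-(prop-1-en-2-yl)cyclodeca-2,6-dien-1-yl 4-hydroxy-3-methoxybenzoate
Conditions: 14 (1.5 equiv), PPh3 (1.5 equiv), diisopropyl azodicarboxylate (1.5 equiv), toluene/THF (4:1), −20 → 20 °C
Reagents that add atoms: none
Why: Mitsunobu esterification, in which the betaine deprotonates only the carboxylic acid of 14 (far more acidic than its phenol, so no protecting group is needed) and the carboxylate displaces the alkoxyphosphonium group by SN2 with inversion at C1, turning the trans-dienol into the cis ester while C10 is untouched; the low-polarity solvent and low temperature disfavour ionisation of the allylic phosphonium ion.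

Step 11
Reactants: 15 (1S,2Z,6Z,10S)-3,7-dimethyl-10-(prop-1-en-2-yl)cyclodeca-2,6-dien-1-yl 4-hydroxy-3-methoxybenzoate
Product: 16 (1R,2Z,6Z,10S)-3,7-dimethyl-10-(propan-2-yl)cyclodeca-2,6-dien-1-yl 4-hydroxy-3-methoxybenzoate
Conditions: RhCl(PPh3)3 (5 mol %), H2 (1 atm), toluene/EtOH (1:1), 20 °C
Reagents that add atoms: none
Why: Homogeneous hydrogenation with the monovalent rhodium complex, which reduces the 1,1-disubstituted alkene much faster than the two trisubstituted ring alkenes and leaves ester and phenol alone; no stereocentre is formed or touched, and the C1 descriptor changes from S to R only because C10 loses CIP rank when isopropenyl becomes isopropyl.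

**Compound list**
1 | nerol [(2Z)-3,7-dimethylocta-2,6-dien-1-ol] | OC/C=C(/C)CCC=C(C)C | starting material
2 | neryl bromide [(2Z)-1-bromo-3,7-dimethylocta-2,6-diene] | BrC/C=C(/C)CCC=C(C)C | intermediate
3 | methyl acetoacetate (methyl 3-oxobutanoate) | COC(=O)CC(C)=O | starting material
4 | methyl (6Z)-7,11-dimethyl-3-oxododeca-6,10-dienoate | COC(=O)CC(=O)CC/C=C(/C)CCC=C(C)C | intermediate
5 | methyl (2E,6Z)-7,11-dimethyl-3-[(trifluoromethanesulfonyl)oxy]dodeca-2,6,10-trienoate | COC(=O)/C=C(/OS(=O)(=O)C(F)(F)F)CC/C=C(/C)CCC=C(C)C | intermediate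
6 | methyl (2Z,6Z)-3,7,11-trimethyldodeca-2,6,10-trienoate | COC(=O)/C=C(/C)CC/C=C(/C)CCC=C(C)C | intermediate
7 | methyl (2Z,6Z,10E)-12-hydroxy-3,7,11-trimethyldodeca-2,6,10-trienoate | COC(=O)/C=C(/C)CC/C=C(/C)CC/C=C(\C)CO | intermediate
8 | methyl (2Z,6Z,10E)-12-bromo-3,7,11-trimethyldodeca-2,6,10-trienoate | COC(=O)/C=C(/C)CC/C=C(/C)CC/C=C(\C)CBr | intermediate
9 | (2Z,6Z,10E)-12-bromo-3,7,11-trimethyldodeca-2,6,10-trien-1-ol | OC/C=C(/C)CC/C=C(/C)CC/C=C(\C)CBr | intermediate
10 | (2Z,6Z,10E)-12-bromo-3,7,11-trimethyldodeca-2,6,10-trienal | O=C/C=C(/C)CC/C=C(/C)CC/C=C(\C)CBr | intermediate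
11 | (2Z,6Z,10E)-12-(dichlorochromio)-3,7,11-trimethyldodeca-2,6,10-trienal (allylchromium of trivalent chromium; chiral ligand not shown) | O=C/C=C(/C)CC/C=C(/C)CC/C=C(\C)C[Cr](Cl)Cl | intermediate
12 | trimethyl{[(1R,2Z,6Z,10S)-3,7-dimethyl-10-(prop-1-en-2-yl)cyclodeca-2,6-dien-1-yl]oxy}silane | C[Si](C)(C)O[C@@H]1/C=C(/C)CC/C=C(/C)CC[C@H]1C(C)=C | intermediate
13 | (1R,2Z,6Z,10S)-3,7-dimethyl-10-(prop-1-en-2-yl)cyclodeca-2,6-dien-1-ol (hydroxyl and isopropenyl trans) | O[C@@H]1/C=C(/C)CC/C=C(/C)CC[C@H]1C(C)=C | intermediate
14 | vanillic acid (4-hydroxy-3-methoxybenzoic acid) | COc1cc(C(=O)O)ccc1O | starting material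
15 | (1S,2Z,6Z,10S)-3,7-dimethyl-10-(prop-1-en-2-yl)cyclodeca-2,6-dien-1-yl 4-hydroxy-3-methoxybenzoate (ester oxygen and isopropenyl cis) | COc1cc(C(=O)O[C@H]2/C=C(/C)CC/C=C(/C)CC[C@H]2C(C)=C)ccc1O | intermediate
16 | (1R,2Z,6Z,10S)-3,7-dimethyl-10-(propan-2-yl)cyclodeca-2,6-dien-1-yl 4-hydroxy-3-methoxybenzoate | COc1cc(C(=O)O[C@H]2/C=C(/C)CC/C=C(/C)CC[C@H]2C(C)C)ccc1O | target

**Step count and risks**
Total steps: 11. Longest linear sequence: 11 steps (1 → 16).

Steps most likely to fail:

Step 9 (ring closure). The chiral chromium complex may give insufficient control of the aldehyde face, or may turn over too slowly for the slow-addition regime so that intermolecular coupling takes over. The fallback uses known chemistry and sets out from 10. The ring would be closed without ligand by stoichiometric CrCl2 (4 equiv) in THF at high dilution, a closure of known type for ω-bromo-farnesals, to give the racemic trans-dienol rac-(1R*,2Z,6Z,10S*)-3,7-dimethyl-10-(prop-1-en-2-yl)cyclodeca-2,6-dien-1-ol F1. F1 would be esterified with (2S)-2-methoxy-2-phenylacetic acid (DCC, DMAP), the diastereomeric esters separated by chromatography, and the ester of the wanted enantiomer, (1R,2Z,6Z,10S)-3,7-dimethyl-10-(prop-1-en-2-yl)cyclodeca-2,6-dien-1-yl (2S)-2-methoxy-2-phenylacetate F2, saponified (LiOH, THF/H2O). The route is rejoined at 13.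

Step 10 (invertive esterification). SN2 displacement at the hindered allylic carbinol by the weakly acidic vanillic acid may be slow, so that ionisation or elimination of the alkoxyphosphonium ion erodes the inversion. The fallback sets out from 13 and 14. 13 would first be inverted with the stronger acid 4-nitrobenzoic acid (PPh3, diisopropyl azodicarboxylate) to (1S,2Z,6Z,10S)-3,7-dimethyl-10-(prop-1-en-2-yl)cyclodeca-2,6-dien-1-yl 4-nitrobenzoate F3, and F3 methanolysed (K2CO3, MeOH) to the cis-dienol (1S,2Z,6Z,10S)-3,7-dimethyl-10-(prop-1-en-2-yl)cyclodeca-2,6-dien-1-ol F4. In parallel, 14 would be acetylated (Ac2O, pyridine) to 4-acetoxy-3-methoxybenzoic acid F5. F4 would be acylated with F5 under Steglich conditions (DCC, DMAP), with retention, to (1S,2Z,6Z,10S)-3,7-dimethyl-10-(prop-1-en-2-yl)cyclodeca-2,6-dien-1-yl 4-acetoxy-3-methoxybenzoate F6, and the phenolic acetate removed with pyrrolidine (CH2Cl2, 0 °C). The route is rejoined at 15.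

Step 5 (allylic oxidation). Site selection between the terminal and the central trisubstituted alkene may be poor, and the alcohol may be over-oxidised. The fallback sets out from 6 and builds the oxidised terminus by degradation and olefination. NBS in aqueous THF at 0 °C, which is selective for the terminal alkene of farnesoates, would give the bromohydrin methyl (2Z,6Z)-10-bromo-11-hydroxy-3,7,11-trimethyldodeca-2,6-dienoate F7, and K2CO3 in MeOH the epoxide methyl (2Z,6Z)-10,11-epoxy-3,7,11-trimethyldodeca-2,6-dienoate F8. Periodic acid (H5IO6, THF/Et2O) would cleave F8 to the aldehyde methyl (2Z,6Z)-3,7-dimethyl-10-oxodeca-2,6-dienoate F9. A Wittig reaction of F9 with 2-(triphenylphosphoranylidene)propanal would give the (E)-enal methyl (2Z,6Z,10E)-3,7,11-trimethyl-12-oxododeca-2,6,10-trienoate F10, and NaBH4/CeCl3 in MeOH at 0 °C would reduce the aldehyde only. The route is rejoined at 7.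

**Further compounds**
F1 | step 9 | rac-(1R*,2Z,6Z,10S*)-3,7-dimethyl-10-(prop-1-en-2-yl)cyclodeca-2,6-dien-1-ol (racemate; one enantiomer drawn) | O[C@@H]1/C=C(/C)CC/C=C(/C)CC[C@H]1C(C)=C
F2 | step 9 | (1R,2Z,6Z,10S)-3,7-dimethyl-10-(prop-1-en-2-yl)cyclodeca-2,6-dien-1-yl (2S)-2-methoxy-2-phenylacetate | CO[C@H](C(=O)O[C@@H]1/C=C(/C)CC/C=C(/C)CC[C@H]1C(C)=C)c1ccccc1
F3 | step 10 | (1S,2Z,6Z,10S)-3,7-dimethyl-10-(prop-1-en-2-yl)cyclodeca-2,6-dien-1-yl 4-nitrobenzoate | O=C(O[C@H]1/C=C(/C)CC/C=C(/C)CC[C@H]1C(C)=C)c1ccc(cc1)[N+](=O)[O-]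
F4 | step 10 | (1S,2Z,6Z,10S)-3,7-dimethyl-10-(prop-1-en-2-yl)cyclodeca-2,6-dien-1-ol | O[C@H]1/C=C(/C)CC/C=C(/C)CC[C@H]1C(C)=C
F5 | step 10 | 4-acetoxy-3-methoxybenzoic acid | COc1cc(C(=O)O)ccc1OC(C)=O
F6 | step 10 | (1S,2Z,6Z,10S)-3,7-dimethyl-10-(prop-1-en-2-yl)cyclodeca-2,6-dien-1-yl 4-acetoxy-3-methoxybenzoate | COc1cc(C(=O)O[C@H]2/C=C(/C)CC/C=C(/C)CC[C@H]2C(C)=C)ccc1OC(C)=O
F7 | step 5 | methyl (2Z,6Z)-10-bromo-11-hydroxy-3,7,11-trimethyldodeca-2,6-dienoate (racemic) | COC(=O)/C=C(/C)CC/C=C(/C)CCC(Br)C(C)(C)O
F8 | step 5 | methyl (2Z,6Z)-10,11-epoxy-3,7,11-trimethyldodeca-2,6-dienoate (racemic) | COC(=O)/C=C(/C)CC/C=C(/C)CCC1OC1(C)C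
F9 | step 5 | methyl (2Z,6Z)-3,7-dimethyl-10-oxodeca-2,6-dienoate | COC(=O)/C=C(/C)CC/C=C(/C)CCC=O
F10 | step 5 | methyl (2Z,6Z,10E)-3,7,11-trimethyl-12-oxododeca-2,6,10-trienoate | COC(=O)/C=C(/C)CC/C=C(/C)CC/C=C(\C)C=O
A1 | direct plan | 2-methyl-5-(propan-2-yl)cyclopentan-1-one | CC1CCC(C(C)C)C1=O
A2 | direct plan | (8R*,8aR*)-5,8a-dimethyl-3-(propan-2-yl)-1,2,3,3a,6,7,8,8a-octahydroazulene-3a,8-diol | CC1=CC2(O)C(C(C)C)CC[C@]2(C)[C@H](O)CC1
A3 | direct plan | (2Z,6Z)-3,7-dimethyl-10-(propan-2-yl)cyclodeca-2,6-dien-1-one (racemic) | O=C1/C=C(/C)CC/C=C(/C)CCC1C(C)C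
A4 | direct plan | (1R,2Z,6Z,10S)-3,7-dimethyl-10-(propan-2-yl)cyclodeca-2,6-dien-1-ol | O[C@H]1/C=C(/C)CC/C=C(/C)CC[C@H]1C(C)C
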